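## Analysis of the target

The target is a eudesmane diester: a trans-fused decalin in which ring A (C1–C5, C10) is saturated and ring B (C5–C10) is a 6-en-8-one whose α-carbon C7 carries the 2-hydroxypropan-2-yl group (C11 with C12, C13 and OH). Four contiguous ring stereocentres must be controlled (eudesmane numbering): C10 (R, quaternary, methyl β), C5 (R, H α, trans to the C10 methyl), C4 (S, acetoxy α and equatorial, methyl β and axial) and C3 (S, acyloxy β and equatorial, trans to the C4 oxygen). The C3 ester is (2S,3R)-2,3-epoxy-2-methylbutanoate, the epoxide of tiglic acid with its two methyl groups cis. Sensitive groups are the glycidic ester (acid, nucleophiles), the vicinal secondary ester/tertiary acetate pair (acyl migration while one hydroxyl is free) and the α-(hydroxyalkyl) enone, which dehydrates to the cross-conjugated dienone under acid. The synthesis is hard because two fully substituted carbons (C4, C10) flank C5, and because of the two tertiary oxygen functions only one is acylated. The strategy rests on C7, an sp2 ring carbon that carries the three-carbon C11 branch and sits between C6=C7 and the oxygenated C8. This is the imprint of an exo enyne metathesis between a vinyl group on C5 (C6 and the future C13) and a but-2-ynyl carbinol arm on C10 (C9, C8, C7, C11, C12).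

## Retrosynthetic reasoning

**C11–O.** Target 28 is cut at the C11–O bond to the isopropenyl dienone 27. A Markovnikov hydration as the last step creates the free tertiary alcohol only after the C4 tertiary alcohol is acetylated, so the two never have to be told apart. The forward step must put H on C13 and O on C11 and leave enone, epoxide and esters alone.

**Ester C–O bonds.** 27 is cut at the acetate to 26, and 26 at the C3 ester to diol 20 and epoxy acid 24. The secondary C3 hydroxyl is acylated first because it is the more reactive one and, once esterified, cannot accept the acetyl group by migration. Acid 24 goes back through epoxy alcohol 23 and allylic alcohol 22 to tiglic acid 21; a Sharpless epoxidation sets both epoxide centres.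

**C8 oxidation level.** Dienone 20 goes back to triol 19 and its silyl ethers 18. The ketone is carried as a carbinol because an electron-poor ynone is a poor metathesis partner; the C8 epimer mixture vanishes on oxidation.

**Key disconnection.** Diene 18 is cut at C6=C7 and C11=C13 and reconnected as vinyl plus alkyne in enyne 17. Any other cut in ring B (C5–C6, C7–C8, C8–C9) would need a separate step to place C6=C7 and attach C11. This cut delivers both in one isomerisation and creates no stereocentre, so all four ring A centres can be set beforehand. The forward reaction must close in the exo sense.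

**Vinyl group.** 17 comes from the C6 aldehyde 16 by Wittig methylenation, 16 from alcohol 15, and 15 from the p-methoxybenzyl ether 14. The aldehyde is unmasked late because it is epimerisable and β-silyloxy. The C8 oxygen is silylated in 14, since a free C8 hydroxyl would close onto the C6 aldehyde as a six-membered lactol.

**C7–C8.** 14 is the bis-silyl ether of diol 13, which is cut at C7–C8 into aldehyde 11 and the propynyl Grignard reagent 12.

**C8–C9 and C3.** Aldehyde 11 arises from enol ether 10 (hydrolysis), 10 from ketone 9 (reduction, sets C3), and 9 from keto aldehyde 8 by one-carbon Wittig homologation. The ketone is reduced while the new aldehyde is still masked as the enol ether.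

**C4–O, then C1–C2 and C5–C10.** 8 is the Rubottom product of silyl enol ether 6 (through epoxide 7); this sets C4 and delivers its oxygen already silylated. 6 is cut at C1–C2 and C5–C10 into diene 4 and methacrolein 5. A diene with only the C4 methyl and the C5 side chain would carry two alkyl directors that oppose each other. The silyloxy group at C3 sends the formyl-bearing carbon next to C5 and leaves the enol ether that becomes the C3/C4 oxygen pattern.

**Diene.** 4 is the enol silyl ether of enone 3, 3 the hydration product of enyne ether 2, and 2 the protected form of the commercial enynol 1.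

## Alternatives that were turned down

**Alternative 1:** The C5–C10 bond is disconnected by a retro-transannular cyclisation to the ten-membered germacrone (A1). Forward, a confined chiral Brønsted acid protonates C1 of the C1=C10 alkene, C5 of the C4=C5 alkene captures the C10 cation, and the C4 cation loses a C3 proton to give eudesma-3,7(11)-dien-8-one (A2).
- For: one step from a commercial sesquiterpene gives all fifteen carbons, both rings, the trans fusion and the C8 carbonyl. On step count and number of C–C bond formations it is clearly stronger than the chosen route.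
- Against: A1 is achiral and conformationally mobile, so the acid must select enantiotopic faces in a cation–olefin cyclisation that can also terminate as the 4(15)- or 4-ene and competes with protonation of the isopropylidene enone. A2 still needs the trans 3β,4α-diol from C3=C4. Its 7(11)-en-8-one must also be turned into the 11-hydroxy-6-en-8-one, a γ-oxidation with transposition of an electron-poor tetrasubstituted alkene that has no clearly selective solution.
- Comparison: the chosen route is longer, but every stereocentre comes from a reaction of predictable sense, and C6=C7 with the C7–C11 branch arrives in the right oxidation pattern from the metathesis.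

**Alternative 2:** Ring A is disconnected at C1–C2 and C5–C10 into (E)-β-ocimene (A3) and methacrolein 5. Forward, a cationic oxazaborolidine Lewis acid joins them to the cyclohexene aldehyde A4, formyl trans to prenyl, setting C5 and C10.
- For: it is the same reaction type as step 4 here, so it is equal on how C5 and C10 are set. It is stronger on carbon economy, because the prenyl group already holds C6, C7, C11, C12 and C13 and only C8 is missing.
- Against: in A3 the methyl and the terminal alkyl group direct in opposite senses and no strong donor decides between them. Ring A arrives with only the C3=C4 alkene, which must be dihydroxylated and inverted at C3 beside a second trisubstituted alkene of like reactivity. Ring B must then be closed by a separate C–C bond formation, C6=C7 introduced by dehydrogenation toward C7 and not C9, and C11 oxidised.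
- Comparison: the chosen route spends two reagent carbons on Wittig steps. In return it has a regiochemically reinforced cycloaddition, the ring A oxygens directly from the enol ether, and C6=C7 without a dehydrogenation.

**Alternative 3:** Ring A is disconnected at C3–C4 by a retro-benzoin from ketol A6 to the trans keto aldehyde A5. Forward, a triazolium-derived carbene turns the C3 aldehyde into an acyl anion equivalent that adds to the C4 methyl ketone, closing ring A and setting C4.
- For: the tertiary C4 carbinol and the C3 carbonyl form in one catalytic, redox-neutral step, and the C3 ketone can be reduced to the 3β alcohol as in step 7 here. On the ring A oxygen pattern it is at least as strong as the Rubottom/reduction pair and needs no oxidant.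
- Against: ring A closes last, so A5 must already hold the trans C5/C10 pair with the quaternary C10, which is a synthesis in itself. The C5 acetyl is epimerisable under the basic carbene conditions, and C4 depends on matching of catalyst and substrate. In A6 ring B holds only a masked C8 ketone, so C7 must be functionalised against C9, the C11 carbinol attached (retro-aldol risk), and C6=C7 introduced by dehydrogenation.
- Comparison: the alternative is stronger at C4. The chosen route builds the whole ring B functionality in one bond reorganisation.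

Key step: step 14

Remark on locants: eudesmane numbering is used throughout (ring A = C1–C5, C10; ring B = C5–C10; C14 on C10, C15 on C4, C11–C13 on C7). For the monocyclic ring A compounds, β is the face of the C10 methyl, so the C5 side chain (C6) is β and the C10 arm (C9) is α.

Assumption: the (S)-configured oxazaborolidinium ion is taken to expose the face of bound methacrolein that leads to 6 (formyl C–H···O binding, s-trans enal, exo approach). If the sense proves opposite, the (R)-catalyst is used and nothing else changes.

## Route

Step 1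
Reactants: 1 (2E)-3-methylpent-2-en-4-yn-1-ol
Product: 2 1-methoxy-4-({[(2E)-3-methylpent-2-en-4-yn-1-yl]oxy}methyl)benzene
Conditions: NaH, 4-methoxybenzyl chloride, Bu4NI (cat.), THF, 0 °C to rt
Reagents that add atoms: 4-methoxybenzyl chloride, COc1ccc(CCl)cc1
Why: Williamson etherification of the primary allylic alkoxide. The p-methoxybenzyl group can later be removed oxidatively without touching silyl ethers or the alkyne.

Step 2
Reactants: 2 1-methoxy-4-({[(2E)-3-methylpent-2-en-4-yn-1-yl]oxy}methyl)benzene
Product: 3 (3E)-5-[(4-methoxyphenyl)methoxy]-3-methylpent-3-en-2-one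
Conditions: Ph3PAuNTf2 (2 mol %), H2O, 1,4-dioxane, 60 °C
Reagents that add atoms: water, O
Why: Markovnikov hydration of the terminal alkyne catalysed by univalent gold gives the methyl enone. The (E) geometry holds the ether oxygen away from the alkyne, so no furan can form, and it is kept in the product.

Step 3
Reactants: 3 (3E)-5-[(4-methoxyphenyl)methoxy]-3-methylpent-3-en-2-one
Product: 4 tert-butyl({(3E)-5-[(4-methoxyphenyl)methoxy]-3-methylpenta-1,3-dien-2-yl}oxy)dimethylsilane
Conditions: tBuMe2SiOTf, Et3N, CH2Cl2, 0 °C
Reagents that add atoms: tert-butyldimethylsilyl trifluoromethanesulfonate, CC(C)(C)[Si](C)(C)OS(=O)(=O)C(F)(F)F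
Why: Soft enolisation of a methyl enone with silyl triflate and amine takes place at the methyl group and gives the cross-conjugated 2-silyloxy diene. The (3E) geometry puts the CH2O group on the outside of the s-cis diene.

Step 4
Reactants: 4 tert-butyl({(3E)-5-[(4-methoxyphenyl)methoxy]-3-methylpenta-1,3-dien-2-yl}oxy)dimethylsilane; 5 methacrolein
Product: 6 (1S,2S)-4-[(tert-butyldimethylsilyl)oxy]-2-{[(4-methoxyphenyl)methoxy]methyl}-1,3-dimethylcyclohex-3-ene-1-carbaldehyde (ring A: C10 methyl β and formyl α, C5 side chain β)
Conditions: (S)-3,3-diphenyl-1-(2-methylphenyl)tetrahydro-1H,3H-pyrrolo[1,2-c][1,3,2]oxazaborole (20 mol %), HN(SO2CF3)2 (17 mol %), CH2Cl2, −78 °C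
Reagents that add atoms: none
Why: Catalytic enantioselective Diels–Alder reaction of a 2-silyloxy diene with an α-substituted acrolein bound to a cationic oxazaborolidine. The silyloxy group (para director) and the terminal CH2O group (ortho director) both place the formyl-bearing carbon next to C5. The exo-formyl transition state usual for methacrolein puts the formyl trans to the C5 side chain, and the catalyst face fixes the absolute configuration of C5 and C10.

Step 5
Reactants: 6 ring A silyl enol ether aldehyde
Product: 8 ring A keto aldehyde (3-oxo; 4α-tert-butyldimethylsilyloxy; 4β-methyl; 5β-CH2OPMB; 10β-methyl; 10α-formyl), via silyloxy epoxide 7 (not isolated)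
Conditions: 3-ClC6H4CO3H, NaHCO3, CH2Cl2, −20 to 0 °C
Reagents that add atoms: 3-chloroperoxybenzoic acid, OOC(=O)c1cccc(Cl)c1
Why: Rubottom oxidation: the peracid epoxidises the electron-rich enol ether on the α face, anti to the C5 side chain and the C10 methyl, which sets C4. The silyloxy oxirane opens with 1,4-silyl shift to the α-silyloxy ketone, so the tertiary alcohol emerges protected. The aldehyde is much slower toward buffered peracid at low temperature.

Step 6
Reactants: 8 ring A keto aldehyde
Product: 9 ring A enol ether ketone (as 8, with 10α-(2-methoxyethenyl) in place of formyl, E/Z mixture)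
Conditions: Ph3P(Cl)CH2OMe, KN(SiMe3)2, THF, −78 to 0 °C
Reagents that add atoms: (methoxymethyl)triphenylphosphonium chloride, COC[P+](c1ccccc1)(c1ccccc1)c1ccccc1.[Cl-]
Why: Wittig methoxymethylenation. The aldehyde, though neopentylic, reacts far faster with the ylide than the α-quaternary, α-silyloxy ketone, and it has no α-hydrogen to lose.

Step 7
Reactants: 9 ring A enol ether ketone
Product: 10 ring A 3β-alcohol (3β-hydroxy; 4α-OTBS; 4β-methyl; 5β-CH2OPMB; 10β-methyl; 10α-(2-methoxyethenyl))
Conditions: NaBH4, MeOH, −20 °C
Reagents that add atoms: none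
Why: Hydride reduction of the cyclohexanone. Attack on the α face, which is axial attack in the chair with both arms equatorial and avoids the axial C4 methyl and the C5 side chain on the β face, gives the equatorial 3β alcohol trans to the C4 oxygen and so sets C3.

Step 8
Reactants: 10 ring A 3β-alcohol
Product: 11 ring A aldehyde (as 10, with 10α-(2-oxoethyl))
Conditions: 0.5 M aq. HCl, THF, 0 °C
Reagents that add atoms: water, O
Why: Acid hydrolysis of the methyl enol ether to the homologated aldehyde. The tertiary silyl ether and the benzylic ether tolerate dilute aqueous acid, and the 3β hydroxyl cannot reach the aldehyde on the opposite face.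

Step 9
Reactants: 11 ring A aldehyde; 12 1-propynylmagnesium bromide
Product: 13 ring A diol (3β-hydroxy; 10α-(2-hydroxypent-3-yn-1-yl), C8 epimers)
Conditions: CH3C≡CMgBr (2.5 equiv), THF, −78 to 0 °C
Reagents that add atoms: none
Why: Grignard addition of the alkynyl nucleophile to the aldehyde; one equivalent is consumed by the C3 hydroxyl. Both C8 epimers form, which does not matter because C8 becomes the ketone.

Step 10
Reactants: 13 ring A diol
Product: 14 ring A bis(triethylsilyl) ether (3β-OTES; 8-OTES; 4α-OTBS; 5β-CH2OPMB)
Conditions: Et3SiOTf, 2,6-lutidine, CH2Cl2, −78 to 0 °C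
Reagents that add atoms: triethylsilyl trifluoromethanesulfonate, CC[Si](CC)(CC)OS(=O)(=O)C(F)(F)F
Why: Silylation of both secondary alcohols with a silyl triflate. The C8 hydroxyl must be capped, since a free one would close onto the C6 aldehyde of 16 as a six-membered lactol.

Step 11
Reactants: 14 ring A bis(triethylsilyl) ether
Product: 15 ring A primary alcohol (5β-CH2OH)
Conditions: DDQ, CH2Cl2/pH 7 buffer, 0 °C
Reagents that add atoms: none
Why: Oxidative cleavage of the p-methoxybenzyl ether (hydride abstraction to the oxocarbenium ion, then hydrolysis). Buffered conditions leave the silyl ethers and the alkyne intact.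

Step 12
Reactants: 15 ring A primary alcohol
Product: 16 ring A C6 aldehyde (5β-formyl)
Conditions: Dess–Martin periodinane, NaHCO3, CH2Cl2, 0 °C to rt
Reagents that add atoms: none
Why: Dess–Martin oxidation of the primary alcohol. The buffered, non-basic medium avoids epimerisation at C5 and β-elimination of the C4 silyloxy group.

Step 13
Reactants: 16 ring A C6 aldehyde
Product: 17 ring A enyne (3β-OTES; 4α-OTBS; 4β-methyl; 5β-vinyl; 10β-methyl; 10α-[2-(triethylsilyloxy)pent-3-yn-1-yl], C8 epimers)
Conditions: Ph3PCH3Br, KN(SiMe3)2, THF, −78 °C to rt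
Reagents that add atoms: methyltriphenylphosphonium bromide, C[P+](c1ccccc1)(c1ccccc1)c1ccccc1.[Br-]
Why: Wittig methylenation. The small ylide should add to the hindered aldehyde faster than it deprotonates C5, whose configuration (side chain equatorial, trans to the C10 arm) is in any case the thermodynamically preferred one.

Step 14
Reactants: 17 ring A enyne
Product: 18 4α-(tert-butyldimethylsilyloxy)-3β,8-bis(triethylsilyloxy)eudesma-6,11(13)-diene (C8 epimers)
Conditions: second-generation Grubbs catalyst (H2IMes)(PCy3)Cl2Ru=CHPh (10 mol %), ethylene (1 atm), toluene (0.005 M), 80 °C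
Reagents that add atoms: none
Why: Ring-closing enyne metathesis; the closest known reaction type is the ruthenium-carbene cyclisation of 1,7-enynes to 1-alkenylcyclohexenes run under ethylene. The methylidene (H2IMes)Cl2Ru=CH2 adds to the alkyne with ruthenium on C7, the ruthenacyclobutene opens to the C7 vinylcarbene with C11 now carrying =CH2, and this carbene closes onto the C5 vinyl group, forming C6=C7 and returning the methylidene. Loading on the vinyl group first with exo addition to the alkyne, or ethylene–alkyne cross-metathesis to the acyclic triene followed by diene ring closure, end at the same product, so ethylene is only a carrier and no atom is gained or lost. Ring B closes in the exo mode as a six-membered ring (C5, C6, C7, C8, C9, C10) with C7 in the ring and C11 outside; the endo mode would put C11 into a seven-membered ring and is disfavoured by ring size. No stereocentre is formed: the trans ring fusion is dictated by C5 and C10, whose two arms are trans and both equatorial in the reacting chair, hence gauche and within bonding distance. The step needs exo over endo closure and ring closure over oligomerisation; six- against seven-membered ring formation, high dilution and the gem-disubstitution at C10 secure them. It also needs tolerance of the oxygen functions, so all three are silyl ethers that cannot chelate the carbene, and the methyl cap keeps the alkyne from the polymerisation seen with terminal alkynes. The epimer mixture at C8 is carried through unchanged.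

Step 15
Reactants: 18 tris-silyl diene
Product: 19 eudesma-6,11(13)-diene-3β,4α,8-triol (C8 epimers)
Conditions: Bu4NF (excess), THF, rt to 45 °C
Reagents that add atoms: none
Why: Fluoride cleavage of all three silyl ethers; the tertiary one needs gentle warming. Basic fluoride is chosen because the dienylic C8 carbinol would ionise under acid.

Step 16
Reactants: 19 diene triol
Product: 20 3β,4α-dihydroxyeudesma-6,11(13)-dien-8-one
Conditions: MnO2 (activated, excess), CH2Cl2, rt
Reagents that add atoms: none
Why: Activated MnO2 oxidises the allylic C8 alcohol far faster than the saturated C3 alcohol, and both C8 epimers converge on one dienone.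

Step 17
Reactants: 21 tiglic acid
Product: 22 (2E)-2-methylbut-2-en-1-ol
Conditions: LiAlH4, Et2O, 0 °C
Reagents that add atoms: none
Why: Hydride reduction of the carboxylic acid to the allylic alcohol; the trisubstituted alkene keeps its (E) geometry.

Step 18
Reactants: 22 (2E)-2-methylbut-2-en-1-ol
Product: 23 [(2R,3R)-2,3-dimethyloxiran-2-yl]methanol
Conditions: Ti(OiPr)4 (10 mol %), diethyl D-(−)-tartrate (12 mol %), tBuOOH, 4 Å molecular sieves, CH2Cl2, −20 °C
Reagents that add atoms: tert-butyl hydroperoxide, CC(C)(C)OO
Why: Sharpless asymmetric epoxidation with the tetravalent titanium tartrate catalyst. The D-(−)-tartrate delivers oxygen to the face that gives the (2R,3R) epoxy alcohol, and the (E) alkene fixes the two methyl groups cis.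

Step 19
Reactants: 23 [(2R,3R)-2,3-dimethyloxiran-2-yl]methanol
Product: 24 (2S,3R)-2,3-dimethyloxirane-2-carboxylic acid
Conditions: RuCl3 (2 mol %), NaIO4, CCl4/MeCN/H2O, rt
Reagents that add atoms: water, O
Why: Catalytic RuO4 oxidation of the primary alcohol to the acid through the aldehyde hydrate; epoxides are inert to it. The C2 descriptor changes from R to S only because the substituent priorities change.

Step 20
Reactants: 20 3β,4α-dihydroxyeudesma-6,11(13)-dien-8-one; 24 (2S,3R)-2,3-dimethyloxirane-2-carboxylic acid
Product: 26 3β-[(2S,3R)-2,3-epoxy-2-methylbutanoyloxy]-4α-hydroxyeudesma-6,11(13)-dien-8-one, via mixed anhydride 25 (not isolated)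
Conditions: 24, 2,4,6-Cl3C6H2COCl, Et3N, THF, 0 °C to rt; then 20, DMAP, toluene, rt
Reagents that add atoms: none
Why: Yamaguchi esterification: DMAP attacks the mixed anhydride at the less hindered carbonyl and the acylpyridinium ion acylates the secondary, equatorial 3β hydroxyl. The tertiary C4 hydroxyl does not react under these conditions.

Step 21
Reactants: 26 C3 epoxy ester
Product: 27 4α-acetoxy-3β-[(2S,3R)-2,3-epoxy-2-methylbutanoyloxy]eudesma-6,11(13)-dien-8-one
Conditions: Ac2O, DMAP, Et3N, CH2Cl2, 40 °C
Reagents that add atoms: acetic anhydride, CC(=O)OC(C)=O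
Why: DMAP-catalysed acetylation of the tertiary alcohol under gentle heating. The neighbouring hydroxyl is already esterified, so no acyl migration can scramble the two esters.

Step 22
Reactants: 27 isopropenyl dienone diester
Product: 28 4α-acetoxy-3β-[(2S,3R)-2,3-epoxy-2-methylbutanoyloxy]-11-hydroxyeudesm-6-en-8-one (target)
Conditions: Mn(dpm)3 (dpm = 2,2,6,6-tetramethylheptane-3,5-dionate, 20 mol %), PhSiH3, O2 (1 atm), iPrOH/CH2Cl2, 0 °C to rt
Reagents that add atoms: dioxygen, O=O
Why: Mukaiyama hydration by metal-hydride hydrogen atom transfer: the trivalent manganese hydride delivers a hydrogen atom to the terminal C13, the tertiary C11 radical is trapped by O2, and the peroxide is reduced in the flask to the alcohol. The 1,1-disubstituted alkene should accept the hydrogen atom faster than the trisubstituted enone CH, and epoxy ester, acetate and ketone are inert.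

## Compound list

1 | (2E)-3-methylpent-2-en-4-yn-1-ol | OC/C=C(\C)C#C | starting material
2 | 1-methoxy-4-({[(2E)-3-methylpent-2-en-4-yn-1-yl]oxy}methyl)benzene | COc1ccc(COC/C=C(\C)C#C)cc1 | intermediate
3 | (3E)-5-[(4-methoxyphenyl)methoxy]-3-methylpent-3-en-2-one | COc1ccc(COC/C=C(\C)C(C)=O)cc1 | intermediate
4 | tert-butyl({(3E)-5-[(4-methoxyphenyl)methoxy]-3-methylpenta-1,3-dien-2-yl}oxy)dimethylsilane | COc1ccc(COC/C=C(\C)C(=C)O[Si](C)(C)C(C)(C)C)cc1 | intermediate
5 | methacrolein | CC(=C)C=O | starting material
6 | (1S,2S)-4-[(tert-butyldimethylsilyl)oxy]-2-{[(4-methoxyphenyl)methoxy]methyl}-1,3-dimethylcyclohex-3-ene-1-carbaldehyde | CC1=C(O[Si](C)(C)C(C)(C)C)CC[C@](C)(C=O)[C@H]1COCc2ccc(OC)cc2 | intermediate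
7 | 3,4α-epoxide of 6 (3-silyloxy oxirane) | C[C@@]12O[C@]1(O[Si](C)(C)C(C)(C)C)CC[C@](C)(C=O)[C@H]2COCc3ccc(OC)cc3 | intermediate (not isolated)
8 | ring A keto aldehyde: 3-oxo, 4α-OTBS, 4β-methyl, 5β-CH2OPMB, 10β-methyl, 10α-formyl | CC(C)(C)[Si](C)(C)O[C@]1(C)C(=O)CC[C@](C)(C=O)[C@H]1COCc2ccc(OC)cc2 | intermediate
9 | ring A enol ether ketone: as 8 with 10α-(2-methoxyethenyl), E/Z mixture | CC(C)(C)[Si](C)(C)O[C@]1(C)C(=O)CC[C@](C)(C=COC)[C@H]1COCc2ccc(OC)cc2 | intermediate
10 | ring A 3β-alcohol: 3β-OH, 4α-OTBS, 10α-(2-methoxyethenyl) | CC(C)(C)[Si](C)(C)O[C@]1(C)[C@@H](O)CC[C@](C)(C=COC)[C@H]1COCc2ccc(OC)cc2 | intermediate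
11 | ring A aldehyde: 3β-OH, 4α-OTBS, 10α-(2-oxoethyl) | CC(C)(C)[Si](C)(C)O[C@]1(C)[C@@H](O)CC[C@](C)(CC=O)[C@H]1COCc2ccc(OC)cc2 | intermediate
12 | 1-propynylmagnesium bromide | CC#C[Mg]Br | starting material
13 | ring A diol: 3β-OH, 10α-(2-hydroxypent-3-yn-1-yl), C8 epimers | CC(C)(C)[Si](C)(C)O[C@]1(C)[C@@H](O)CC[C@](C)(CC(O)C#CC)[C@H]1COCc2ccc(OC)cc2 | intermediate
14 | ring A bis(triethylsilyl) ether: 3β-OTES, 8-OTES, 4α-OTBS, 5β-CH2OPMB | CC(C)(C)[Si](C)(C)O[C@]1(C)[C@@H](O[Si](CC)(CC)CC)CC[C@](C)(CC(O[Si](CC)(CC)CC)C#CC)[C@H]1COCc2ccc(OC)cc2 | intermediate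
15 | ring A primary alcohol: 5β-CH2OH | CC(C)(C)[Si](C)(C)O[C@]1(C)[C@@H](O[Si](CC)(CC)CC)CC[C@](C)(CC(O[Si](CC)(CC)CC)C#CC)[C@H]1CO | intermediate
16 | ring A C6 aldehyde: 5β-formyl | CC(C)(C)[Si](C)(C)O[C@]1(C)[C@@H](O[Si](CC)(CC)CC)CC[C@](C)(CC(O[Si](CC)(CC)CC)C#CC)[C@H]1C=O | intermediate
17 | ring A enyne: 3β-OTES, 4α-OTBS, 4β-methyl, 5β-vinyl, 10β-methyl, 10α-[2-(triethylsilyloxy)pent-3-yn-1-yl], C8 epimers | CC(C)(C)[Si](C)(C)O[C@]1(C)[C@@H](O[Si](CC)(CC)CC)CC[C@](C)(CC(O[Si](CC)(CC)CC)C#CC)[C@H]1C=C | intermediate
18 | 4α-(tert-butyldimethylsilyloxy)-3β,8-bis(triethylsilyloxy)eudesma-6,11(13)-diene, C8 epimers | CC(C)(C)[Si](C)(C)O[C@]1(C)[C@@H](O[Si](CC)(CC)CC)CC[C@]2(C)CC(O[Si](CC)(CC)CC)C(C(C)=C)=C[C@H]21 | intermediate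
19 | eudesma-6,11(13)-diene-3β,4α,8-triol, C8 epimers | O[C@]1(C)[C@@H](O)CC[C@]2(C)CC(O)C(C(C)=C)=C[C@H]21 | intermediate
20 | 3β,4α-dihydroxyeudesma-6,11(13)-dien-8-one | O[C@]1(C)[C@@H](O)CC[C@]2(C)CC(=O)C(C(C)=C)=C[C@H]21 | intermediate
21 | tiglic acid | C/C=C(\C)C(=O)O | starting material
22 | (2E)-2-methylbut-2-en-1-ol | C/C=C(\C)CO | intermediate
23 | [(2R,3R)-2,3-dimethyloxiran-2-yl]methanol | OC[C@@]1(C)O[C@@H]1C | intermediate
24 | (2S,3R)-2,3-dimethyloxirane-2-carboxylic acid | OC(=O)[C@@]1(C)O[C@@H]1C | intermediate
25 | (2S,3R)-2,3-dimethyloxirane-2-carboxylic 2,4,6-trichlorobenzoic anhydride | O=C(OC(=O)[C@@]1(C)O[C@@H]1C)c1c(Cl)cc(Cl)cc1Cl | intermediate (not isolated)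
26 | 3β-[(2S,3R)-2,3-epoxy-2-methylbutanoyloxy]-4α-hydroxyeudesma-6,11(13)-dien-8-one | O[C@]1(C)[C@@H](OC(=O)[C@@]2(C)O[C@@H]2C)CC[C@]2(C)CC(=O)C(C(C)=C)=C[C@H]21 | intermediate
27 | 4α-acetoxy-3β-[(2S,3R)-2,3-epoxy-2-methylbutanoyloxy]eudesma-6,11(13)-dien-8-one | CC(=O)O[C@]1(C)[C@@H](OC(=O)[C@@]2(C)O[C@@H]2C)CC[C@]2(C)CC(=O)C(C(C)=C)=C[C@H]21 | intermediate
28 | (3S,4S,5R,10R)-4-acetoxy-3-[(2S,3R)-2,3-epoxy-2-methylbutanoyloxy]-11-hydroxyeudesm-6-en-8-one | CC(=O)O[C@]1(C)[C@@H](OC(=O)[C@@]2(C)O[C@@H]2C)CC[C@]2(C)CC(=O)C(C(C)(C)O)=C[C@H]21 | target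

## Step count and least certain steps

Total: 22 steps. Longest linear sequence: 19 steps (steps 1–16 and 20–22); the epoxy acid takes three steps (17–19).

**Step 14 (key step).** Loading of the carbene onto the C5 vinyl group, which lies between two fully substituted carbons, may be so slow that the sequence stalls at the acyclic triene from ethylene–alkyne cross-metathesis or drifts into oligomerisation.
Fallback: close ring B by an aldol condensation, starting from aldehyde 11 and returning at dienone 20.
- Silylation (Et3SiCl, imidazole) gives the 3-O-triethylsilyl aldehyde F1.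
- CH2=C(CH3)CH2MgCl adds to give the methallyl carbinol F2.
- Dess–Martin oxidation gives the β,γ-unsaturated C8 ketone F3.
- DDQ removes the benzylic ether to give the hydroxy ketone F4, which may sit partly as its hemiketal.
- Dess–Martin oxidation gives the keto aldehyde F5.
- Piperidine/AcOH condenses the doubly activated C7 methylene with the C6 aldehyde and dehydrates to the bis-silyl dienone F6.
- Bu4NF then gives 20.

**Step 22.** The hydrogen atom may be transferred to the enone instead, or the delocalised C11/C6 allyl radical may be trapped by oxygen at C6, giving the transposed 6-oxygenated 7(11)-enone.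
Fallback from 27 to 28: ionic Markovnikov addition. Hg(OAc)2 in THF/H2O places divalent mercury on C13 and water on the tertiary C11 to give the organomercurial F7, which Bu3SnH reduces to 28 without touching the ketone.

**Step 4.** The diene is more substituted than usual partners of this catalyst. Exo/endo and facial selectivity may erode, and the strongly acidic catalyst may protodesilylate the diene.
Fallback from 4 and 5, returning at 10: racemic cycloaddition and resolution.
- Me2AlCl in CH2Cl2 at −78 °C gives racemic 6, that is 6 with its mirror image ent-6 F8.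
- Steps 5–7 on the racemate pass through ent-7 F9, ent-8 F10 and ent-9 F11 to racemic 10, containing ent-10 F12.
- Esterification with (S)-2-methoxy-2-phenylacetic acid (DCC, DMAP) gives the diastereomers (S)-O-methylmandelate of 10 F13 and (S)-O-methylmandelate of ent-10 F14, separable on silica.
- K2CO3/MeOH on F13 returns 10.

**Step 21.** Acylation of the hindered tertiary C4 hydroxyl may be slow, and forcing it invites enol acetylation of the dienone or opening of the glycidic ester.
Fallback from 20, returning at 27: acetylate before the epoxide is present.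
- Chloroacetic anhydride/pyridine gives the 3-O-chloroacetate F15.
- Ac2O with catalytic Sc(OTf)3 in MeCN at −20 °C gives the 3-O-chloroacetate 4-O-acetate F16.
- Thiourea/NaHCO3 in MeOH frees the 4α-acetoxy-3β-hydroxy dienone F17.
- Esterification of F17 with 24 as in step 20 gives 27.

**Step 13.** The basic ylide may enolise the hindered aldehyde, with epimerisation at C5 or β-elimination of the C4 silyloxy group.
Fallback from 16 to 17: Peterson olefination. The weakly basic Me3SiCH2MgCl adds to give the β-hydroxysilane F18, and KH in THF eliminates it to 17.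

## Further compounds

F1 | step 14 | 3-O-triethylsilyl ether of aldehyde 11 | CC(C)(C)[Si](C)(C)O[C@]1(C)[C@@H](O[Si](CC)(CC)CC)CC[C@](C)(CC=O)[C@H]1COCc2ccc(OC)cc2
F2 | step 14 | methallyl carbinol, 10α-(2-hydroxy-4-methylpent-4-en-1-yl), C8 epimers | CC(C)(C)[Si](C)(C)O[C@]1(C)[C@@H](O[Si](CC)(CC)CC)CC[C@](C)(CC(O)CC(C)=C)[C@H]1COCc2ccc(OC)cc2
F3 | step 14 | β,γ-unsaturated C8 ketone, 10α-(4-methyl-2-oxopent-4-en-1-yl) | CC(C)(C)[Si](C)(C)O[C@]1(C)[C@@H](O[Si](CC)(CC)CC)CC[C@](C)(CC(=O)CC(C)=C)[C@H]1COCc2ccc(OC)cc2
F4 | step 14 | hydroxy ketone, 5β-CH2OH | CC(C)(C)[Si](C)(C)O[C@]1(C)[C@@H](O[Si](CC)(CC)CC)CC[C@](C)(CC(=O)CC(C)=C)[C@H]1CO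
F5 | step 14 | keto aldehyde, 5β-formyl | CC(C)(C)[Si](C)(C)O[C@]1(C)[C@@H](O[Si](CC)(CC)CC)CC[C@](C)(CC(=O)CC(C)=C)[C@H]1C=O
F6 | step 14 | 4α-(tert-butyldimethylsilyloxy)-3β-(triethylsilyloxy)eudesma-6,11(13)-dien-8-one | CC(C)(C)[Si](C)(C)O[C@]1(C)[C@@H](O[Si](CC)(CC)CC)CC[C@]2(C)CC(=O)C(C(C)=C)=C[C@H]21
F7 | step 22 | 13-(acetoxymercurio)-11-hydroxy adduct of 27, C11 epimers | CC(=O)O[C@]1(C)[C@@H](OC(=O)[C@@]2(C)O[C@@H]2C)CC[C@]2(C)CC(=O)C(C(C)(O)C[Hg]OC(C)=O)=C[C@H]21
F8 | step 4 | ent-6 | CC1=C(O[Si](C)(C)C(C)(C)C)CC[C@@](C)(C=O)[C@@H]1COCc2ccc(OC)cc2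
F9 | step 4 | ent-7 | C[C@]12O[C@@]1(O[Si](C)(C)C(C)(C)C)CC[C@@](C)(C=O)[C@@H]2COCc3ccc(OC)cc3
F10 | step 4 | ent-8 | CC(C)(C)[Si](C)(C)O[C@@]1(C)C(=O)CC[C@@](C)(C=O)[C@@H]1COCc2ccc(OC)cc2
F11 | step 4 | ent-9 | CC(C)(C)[Si](C)(C)O[C@@]1(C)C(=O)CC[C@@](C)(C=COC)[C@@H]1COCc2ccc(OC)cc2
F12 | step 4 | ent-10 | CC(C)(C)[Si](C)(C)O[C@@]1(C)[C@H](O)CC[C@@](C)(C=COC)[C@@H]1COCc2ccc(OC)cc2
F13 | step 4 | (S)-O-methylmandelate of 10 | CC(C)(C)[Si](C)(C)O[C@]1(C)[C@@H](OC(=O)[C@@H](OC)c2ccccc2)CC[C@](C)(C=COC)[C@H]1COCc3ccc(OC)cc3
F14 | step 4 | (S)-O-methylmandelate of ent-10 | CC(C)(C)[Si](C)(C)O[C@@]1(C)[C@H](OC(=O)[C@@H](OC)c2ccccc2)CC[C@@](C)(C=COC)[C@@H]1COCc3ccc(OC)cc3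
F15 | step 21 | 3β-(chloroacetoxy)-4α-hydroxyeudesma-6,11(13)-dien-8-one | O[C@]1(C)[C@@H](OC(=O)CCl)CC[C@]2(C)CC(=O)C(C(C)=C)=C[C@H]21
F16 | step 21 | 4α-acetoxy-3β-(chloroacetoxy)eudesma-6,11(13)-dien-8-one | CC(=O)O[C@]1(C)[C@@H](OC(=O)CCl)CC[C@]2(C)CC(=O)C(C(C)=C)=C[C@H]21
F17 | step 21 | 4α-acetoxy-3β-hydroxyeudesma-6,11(13)-dien-8-one | CC(=O)O[C@]1(C)[C@@H](O)CC[C@]2(C)CC(=O)C(C(C)=C)=C[C@H]21
F18 | step 13 | β-hydroxysilane, 5β-[1-hydroxy-2-(trimethylsilyl)ethyl], C6 epimers | CC(C)(C)[Si](C)(C)O[C@]1(C)[C@@H](O[Si](CC)(CC)CC)CC[C@](C)(CC(O[Si](CC)(CC)CC)C#CC)[C@H]1C(O)C[Si](C)(C)C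
A1 | alternative 1 | germacrone | O=C1C/C(C)=C/CC/C(C)=C/CC1=C(C)C
A2 | alternative 1 | eudesma-3,7(11)-dien-8-one (5α-H, 10β-methyl) | CC1=CCC[C@]2(C)CC(=O)C(=C(C)C)C[C@H]21
A3 | alternative 2 | (E)-β-ocimene | C=C/C(C)=C/CC=C(C)C
A4 | alternative 2 | 1,3-dimethyl-2-(3-methylbut-2-enyl)cyclohex-3-ene-1-carbaldehyde (formyl trans to prenyl) | O=C[C@@]1(C)CCC=C(C)[C@@H]1CC=C(C)C
A5 | alternative 3 | trans keto aldehyde, 3-oxopropyl and acetyl on the ring B ketal | O=CCC[C@]1(C)CC2(OCCO2)CC[C@H]1C(C)=O
A6 | alternative 3 | 4α-hydroxy-eudesmane-3,8-dione 8-ethylene ketal | O[C@]1(C)C(=O)CC[C@]2(C)CC3(OCCO3)CC[C@H]21
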